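**Retrosynthetic overview**
1. Target ⇐ hydrogenolysis of a protected trimer (12 benzyl ethers, two blocking aryl bromides). Before that, the 3-OH groups of the middle and bottom units are inverted by oxidation/L-Selectride, which gives the all-cis middle unit and turns (+)-catechin into the epicatechin unit.
2. The two C4→C8 bonds come from Friedel–Crafts steps, each trans to the C3 oxygen: the top unit reacts as a 3,4-diacetate (O-activated), the middle unit as a 4-thioether (S-activated afterwards). A C6 bromine on both 5-deoxy units leaves C8 as the only open A-ring position.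
3. Both 5-deoxy units come from one (2S)-flav-3-ene by two face-complementary C–O bond formations: Prévost diacetoxylation (C3–O cis to the aryl) and epoxidation/thiolysis (C3–O trans to the aryl).
4. Key disconnection is the pyran O1–C2 bond: an enantioselective dehydrative oxa-cyclisation of the chalcone-derived allylic alcohol; the chalcone comes from a Claisen–Schmidt condensation.
5. Ring order: pyran ring of the 5-deoxy monomer first, then the top–middle bond, then the middle–bottom bond (bottom pyran from the chiral pool).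

Assumption: 1-(5-bromo-2,4-dihydroxyphenyl)ethanone, 3,4,5-tris(benzyloxy)benzaldehyde and (+)-catechin are bought; "cis/trans" below always refers to the C2 aryl group or the neighbouring substituent in flavan numbering.

**Step 1**
Reactants: 1 1-(5-bromo-2,4-dihydroxyphenyl)ethanone
Product: 2 1-[4-(benzyloxy)-5-bromo-2-hydroxyphenyl]ethanone
Conditions: BnBr (1.05 equiv), K2CO3 (1.1 equiv), acetone, reflux
Reagents that add atoms: benzyl bromide BrCc1ccccc1
Why: Williamson etherification goes only at the 4-OH because the 2-OH is hydrogen-bonded to the ketone.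

**Step 2**
Reactants: 2 1-[4-(benzyloxy)-5-bromo-2-hydroxyphenyl]ethanone; 3 3,4,5-tris(benzyloxy)benzaldehyde
Product: 4 (E)-1-[4-(benzyloxy)-5-bromo-2-hydroxyphenyl]-3-[3,4,5-tris(benzyloxy)phenyl]prop-2-en-1-one
Conditions: KOH, EtOH/THF, rt; then AcOH
Reagents that add atoms: none
Why: Claisen–Schmidt condensation gives the (E)-2'-hydroxychalcone.

**Step 3**
Reactants: 4 (E)-1-[4-(benzyloxy)-5-bromo-2-hydroxyphenyl]-3-[3,4,5-tris(benzyloxy)phenyl]prop-2-en-1-one
Product: 6 (2S)-7-(benzyloxy)-6-bromo-2-[3,4,5-tris(benzyloxy)phenyl]-2H-chromene, via racemic allylic alcohol 5 (not isolated)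
Conditions: NaBH4, CeCl3·7H2O, THF/MeOH, −20 °C; NaHCO3 work-up, crude into toluene; IDPi (5 mol %; BINOL-derived imidodiphosphorimidate, 3,3'-bis[3,5-bis(trifluoromethyl)phenyl], N-triflyl core, enantiomer chosen for 2S), 5 Å MS, −40 °C
Reagents that add atoms: none
Why: Proposed new method: after Luche 1,2-reduction to racemic 5, the confined chiral IDPi acid ionises the allylic alcohol to a planar 1,3-diarylallyl cation/vinylogous ortho-quinone methide held as a contact ion pair with the chiral anion, and the phenol oxygen closes the O1–C2 bond (oxa-6π electrocyclisation/intramolecular allylic etherification) on one face, so both enantiomers of 5 converge on (2S)-6; the closest known reaction type is the chiral N-triflylphosphoramide-catalysed intramolecular allylic substitution of tertiary 2-(1-hydroxyallyl)phenols to 4-substituted 2-aryl-2H-chromenes, not shown for secondary, 4-unsubstituted, polyalkoxylated substrates or with IDPi acids.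

**Step 4**
Reactants: 6 (2S)-7-(benzyloxy)-6-bromo-2-[3,4,5-tris(benzyloxy)phenyl]-2H-chromene
Product: 8 (2R,3S,4S)-7-(benzyloxy)-6-bromo-2-[3,4,5-tris(benzyloxy)phenyl]chromane-3,4-diyl diacetate, via trans-iodoacetate 7 (not isolated)
Conditions: I2 (1.05 equiv), AgOAc (2.3 equiv), dry AcOH/CH2Cl2, 0 °C → rt, dark
Reagents that add atoms: silver acetate CC(=O)[O-].[Ag+]; iodine II (stays only in 7)
Why: Prévost reaction: iodonium forms trans to the C2 aryl, acetate opens it at benzylic C4, and the C4 acetate then displaces iodide at C3 with inversion (acetoxonium ion), so the C3–O bond ends cis to the aryl (2,3-cis) and the second acetate enters C4 trans to it.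

**Step 5**
Reactants: 6 (2S)-7-(benzyloxy)-6-bromo-2-[3,4,5-tris(benzyloxy)phenyl]-2H-chromene
Product: 10 (2R,3R,4R)-7-(benzyloxy)-6-bromo-4-[(2,6-dimethylphenyl)sulfanyl]-2-[3,4,5-tris(benzyloxy)phenyl]chroman-3-ol, via epoxide 9 (not isolated)
Conditions: DMDO (1.05 equiv), acetone/CH2Cl2, −40 °C; volatiles off cold; 2,6-Me2C6H3SH (1.5 equiv), Et3N (cat.), CH2Cl2, −40 → 0 °C
Reagents that add atoms: dimethyldioxirane CC1(C)OO1; 2,6-dimethylbenzenethiol Cc1cccc(C)c1S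
Why: Epoxidation occurs trans to the C2 aryl and sets the C3–O bond (2,3-trans); thiolate epoxide opening at benzylic C4 with inversion installs a soft leaving group that survives hard Lewis acids.

**Step 6**
Reactants: 8 (2R,3S,4S)-7-(benzyloxy)-6-bromo-2-[3,4,5-tris(benzyloxy)phenyl]chromane-3,4-diyl diacetate; 10 (2R,3R,4R)-7-(benzyloxy)-6-bromo-4-[(2,6-dimethylphenyl)sulfanyl]-2-[3,4,5-tris(benzyloxy)phenyl]chroman-3-ol
Product: 11 top–middle dimer (top unit 3-O-acetyl, 2,3-cis-3,4-trans, C4 bonded to C8 of the middle unit; middle unit unchanged from 10)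
Conditions: TMSOTf (0.2 equiv), 4 Å MS, CH2Cl2, −78 → −30 °C, slow addition of 8 to 10 (2.5 equiv, excess recovered); Et3N quench
Reagents that add atoms: none
Why: Friedel–Crafts alkylation: the C3 acetate participates in ionisation of the C4 acetate, C8 of 10 (C6 is blocked by bromine) attacks C4 trans to the C3 oxygen, and the hindered thioether is not activated by the hard Lewis acid.

**Step 7**
Reactants: 12 (+)-catechin
Product: 13 (2R,3S)-5,7-bis(benzyloxy)-2-[3,4-bis(benzyloxy)phenyl]chroman-3-ol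
Conditions: BnBr (4.4 equiv), K2CO3, DMF, 0 °C → rt
Reagents that add atoms: benzyl bromide BrCc1ccccc1
Why: Williamson etherification of the four phenols; the secondary alcohol is not alkylated under carbonate conditions.

**Step 8**
Reactants: 11 top–middle dimer; 13 (2R,3S)-5,7-bis(benzyloxy)-2-[3,4-bis(benzyloxy)phenyl]chroman-3-ol
Product: 14 protected trimer (top unit as in 11; middle unit 2,3-trans-3,4-trans with C4 bonded to C8 of tetra-O-benzylcatechin)
Conditions: AgBF4 (1.5 equiv), 13 (3 equiv), THF/CH2Cl2, −20 → 0 °C, dark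
Reagents that add atoms: none
Why: Thiophilic Ag(I) activation of the C4–S bond gives the benzylic cation, which undergoes Friedel–Crafts capture by C8 of the phloroglucinol ring of 13 (the most nucleophilic arene present) trans to the middle 3-OH.

**Step 9**
Reactants: 14 protected trimer
Product: 15 diketone (C3 ketones in the middle and bottom units; top 3-OAc kept)
Conditions: Dess–Martin periodinane (3 equiv), CH2Cl2, 0 °C → rt
Reagents that add atoms: none
Why: Dess–Martin oxidation converts the two free secondary alcohols to ketones, while the top C3 oxygen is protected as the acetate and the C2/C4 aryl groups stay in their cis (both pseudo-equatorial) arrangement.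

**Step 10**
Reactants: 15 diketone
Product: 17 protected trimer triol (all units 2,3-cis; top 3,4-trans; middle 3,4-cis), via diol acetate 16 (not isolated)
Conditions: L-Selectride (8 equiv), LiBr, THF, −78 → −20 °C; then 2 M NaOH, H2O2, MeOH, 0 °C → rt
Reagents that add atoms: none
Why: L-Selectride reduction delivers hydride to the face opposite the pseudo-equatorial aryl groups at C2 (and C4), giving axial 3-OH cis to the aryl groups in both rings (all-cis middle unit, epicatechin-type bottom unit); the basic peroxide work-up saponifies the acetate.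

**Step 11**
Reactants: 17 protected trimer triol
Product: 18 epirobinetinidol-(4β→8)-epirobinetinidol-(4α→8)-epicatechin (target)
Conditions: H2 (1 atm), 20 % Pd(OH)2/C, Et3N (2.5 equiv), THF/MeOH/H2O, rt; Sephadex LH-20
Reagents that add atoms: none
Why: Catalytic hydrogenolysis removes the twelve benzyl ethers and both aryl bromides without touching any stereocentre.

**Compound list**
1 | 1-(5-bromo-2,4-dihydroxyphenyl)ethanone | CC(=O)c1cc(Br)c(O)cc1O | starting material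
2 | 1-[4-(benzyloxy)-5-bromo-2-hydroxyphenyl]ethanone | CC(=O)c1cc(Br)c(OCc2ccccc2)cc1O | intermediate
3 | 3,4,5-tris(benzyloxy)benzaldehyde | O=Cc1cc(OCc2ccccc2)c(OCc2ccccc2)c(OCc2ccccc2)c1 | starting material
4 | (E)-1-[4-(benzyloxy)-5-bromo-2-hydroxyphenyl]-3-[3,4,5-tris(benzyloxy)phenyl]prop-2-en-1-one | O=C(/C=C/c1cc(OCc2ccccc2)c(OCc2ccccc2)c(OCc2ccccc2)c1)c1cc(Br)c(OCc2ccccc2)cc1O | intermediate
5 | racemic (E)-1-[4-(benzyloxy)-5-bromo-2-hydroxyphenyl]-3-[3,4,5-tris(benzyloxy)phenyl]prop-2-en-1-ol | OC(/C=C/c1cc(OCc2ccccc2)c(OCc2ccccc2)c(OCc2ccccc2)c1)c1cc(Br)c(OCc2ccccc2)cc1O | intermediate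
6 | (2S)-7-(benzyloxy)-6-bromo-2-[3,4,5-tris(benzyloxy)phenyl]-2H-chromene | Brc1cc2C=C[C@@H](c3cc(OCc4ccccc4)c(OCc4ccccc4)c(OCc4ccccc4)c3)Oc2cc1OCc1ccccc1 | intermediate
7 | (2R,3R,4R)-7-(benzyloxy)-6-bromo-3-iodo-2-[3,4,5-tris(benzyloxy)phenyl]chroman-4-yl acetate (I trans to aryl, OAc trans to I) | c1ccccc1COc1cc2O[C@H](c3cc(OCc4ccccc4)c(OCc4ccccc4)c(OCc4ccccc4)c3)[C@@H](I)[C@H](OC(C)=O)c2cc1Br | intermediate
8 | (2R,3S,4S)-7-(benzyloxy)-6-bromo-2-[3,4,5-tris(benzyloxy)phenyl]chromane-3,4-diyl diacetate (2,3-cis-3,4-trans) | c1ccccc1COc1cc2O[C@H](c3cc(OCc4ccccc4)c(OCc4ccccc4)c(OCc4ccccc4)c3)[C@H](OC(C)=O)[C@@H](OC(C)=O)c2cc1Br | intermediate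
9 | (2R,3S,4S)-7-(benzyloxy)-6-bromo-3,4-epoxy-2-[3,4,5-tris(benzyloxy)phenyl]chromane (epoxide trans to aryl) | c1ccccc1COc1cc2O[C@H](c3cc(OCc4ccccc4)c(OCc4ccccc4)c(OCc4ccccc4)c3)[C@H]3O[C@H]3c2cc1Br | intermediate
10 | (2R,3R,4R)-7-(benzyloxy)-6-bromo-4-[(2,6-dimethylphenyl)sulfanyl]-2-[3,4,5-tris(benzyloxy)phenyl]chroman-3-ol (2,3-trans-3,4-trans) | c1ccccc1COc1cc2O[C@H](c3cc(OCc4ccccc4)c(OCc4ccccc4)c(OCc4ccccc4)c3)[C@@H](O)[C@H](Sc3c(C)cccc3C)c2cc1Br | intermediate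
11 | top–middle dimer: 3-O-acetyl 2,3-cis-3,4-trans top unit, C4 bonded to C8 of the middle unit, which keeps the 4-arylsulfanyl group and the 2,3-trans 3-OH; both units 6-bromo, phenols benzylated | c1ccccc1COc1cc2O[C@H](c3cc(OCc4ccccc4)c(OCc4ccccc4)c(OCc4ccccc4)c3)[C@H](OC(C)=O)[C@H](c2cc1Br)c1c(OCc3ccccc3)c(Br)cc2[C@@H](Sc3c(C)cccc3C)[C@H](O)[C@@H](c3cc(OCc4ccccc4)c(OCc4ccccc4)c(OCc4ccccc4)c3)Oc12 | intermediate
12 | (+)-catechin | Oc1cc(O)c2C[C@H](O)[C@@H](c3ccc(O)c(O)c3)Oc2c1 | starting material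
13 | (2R,3S)-5,7-bis(benzyloxy)-2-[3,4-bis(benzyloxy)phenyl]chroman-3-ol (tetra-O-benzylcatechin) | c1ccccc1COc1cc(OCc2ccccc2)c2C[C@H](O)[C@@H](c3ccc(OCc4ccccc4)c(OCc4ccccc4)c3)Oc2c1 | intermediate
14 | protected trimer: top unit as in 11; middle unit 2,3-trans-3,4-trans, C4 bonded to C8 of tetra-O-benzylcatechin | c1ccccc1COc1cc2O[C@H](c3cc(OCc4ccccc4)c(OCc4ccccc4)c(OCc4ccccc4)c3)[C@H](OC(C)=O)[C@H](c2cc1Br)c1c(OCc3ccccc3)c(Br)cc2[C@@H](c3c(OCc4ccccc4)cc(OCc4ccccc4)c4C[C@H](O)[C@@H](c5ccc(OCc6ccccc6)c(OCc6ccccc6)c5)Oc34)[C@H](O)[C@@H](c3cc(OCc4ccccc4)c(OCc4ccccc4)c(OCc4ccccc4)c3)Oc12 | intermediate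
15 | diketone: 14 with C3 ketones in the middle and bottom units | c1ccccc1COc1cc2O[C@H](c3cc(OCc4ccccc4)c(OCc4ccccc4)c(OCc4ccccc4)c3)[C@H](OC(C)=O)[C@H](c2cc1Br)c1c(OCc3ccccc3)c(Br)cc2[C@@H](c3c(OCc4ccccc4)cc(OCc4ccccc4)c4CC(=O)[C@@H](c5ccc(OCc6ccccc6)c(OCc6ccccc6)c5)Oc34)C(=O)[C@@H](c3cc(OCc4ccccc4)c(OCc4ccccc4)c(OCc4ccccc4)c3)Oc12 | intermediate
16 | diol acetate: middle and bottom 3-OH cis to the C2 aryl groups, top 3-OAc still present | c1ccccc1COc1cc2O[C@H](c3cc(OCc4ccccc4)c(OCc4ccccc4)c(OCc4ccccc4)c3)[C@H](OC(C)=O)[C@H](c2cc1Br)c1c(OCc3ccccc3)c(Br)cc2[C@@H](c3c(OCc4ccccc4)cc(OCc4ccccc4)c4C[C@@H](O)[C@@H](c5ccc(OCc6ccccc6)c(OCc6ccccc6)c5)Oc34)[C@@H](O)[C@@H](c3cc(OCc4ccccc4)c(OCc4ccccc4)c(OCc4ccccc4)c3)Oc12 | intermediate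
17 | protected trimer triol: all units 2,3-cis; top 3,4-trans; middle 3,4-cis; twelve benzyl ethers, two 6-bromides | c1ccccc1COc1cc2O[C@H](c3cc(OCc4ccccc4)c(OCc4ccccc4)c(OCc4ccccc4)c3)[C@H](O)[C@H](c2cc1Br)c1c(OCc3ccccc3)c(Br)cc2[C@@H](c3c(OCc4ccccc4)cc(OCc4ccccc4)c4C[C@@H](O)[C@@H](c5ccc(OCc6ccccc6)c(OCc6ccccc6)c5)Oc34)[C@@H](O)[C@@H](c3cc(OCc4ccccc4)c(OCc4ccccc4)c(OCc4ccccc4)c3)Oc12 | intermediate
18 | epirobinetinidol-(4β→8)-epirobinetinidol-(4α→8)-epicatechin; top (2R,3R,4R), middle (2R,3R,4S), bottom (2R,3R) | Oc1ccc2c(c1)O[C@H](c1cc(O)c(O)c(O)c1)[C@H](O)[C@H]2c1c(O)ccc2c1O[C@H](c1cc(O)c(O)c(O)c1)[C@H](O)[C@@H]2c1c(O)cc(O)c2c1O[C@H](c1ccc(O)c(O)c1)[C@H](O)C2 | target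

**Step count:** 11 steps in total. Longest linear sequence: 9 (steps 1, 2, 3, 4, 6, 8, 9, 10, 11).

**Three steps most likely to fail**

Step 3 (the proposed new cyclisation). Possible failures are uncatalysed racemic ring closure of 5, acid-mediated ring opening (racemisation) of 6, or flavene dimerisation. The fallback uses known chemistry, sets out from 2 and comes back at 6. Condense 2 with DMF dimethyl acetal (neat, 95 °C) to (E)-1-[4-(benzyloxy)-5-bromo-2-hydroxyphenyl]-3-(dimethylamino)prop-2-en-1-one F1 and close it with HCl in CH2Cl2 to 7-(benzyloxy)-6-bromo-4H-chromen-4-one F2. Add 3,4,5-tris(benzyloxy)phenylboronic acid by Pd(OCOCF3)2/t-BuPyOx-catalysed asymmetric conjugate arylation (NH4PF6, H2O, ClCH2CH2Cl, 60 °C, ligand enantiomer chosen for 2S) to give (2S)-7-(benzyloxy)-6-bromo-2-[3,4,5-tris(benzyloxy)phenyl]chroman-4-one F3. Reduce with NaBH4 to the 2,4-cis alcohol (2S,4S)-7-(benzyloxy)-6-bromo-2-[3,4,5-tris(benzyloxy)phenyl]chroman-4-ol F4 and dehydrate (Burgess reagent, or MsCl/Et3N then DBU) to 6.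

Step 4 (Prévost diacetoxylation). The very electron-rich chromene and arenes may suffer aryl iodination or iodonium formation on the wrong face. The fallback sets out from 6 (through its epoxide 9, made as in step 5) and comes back at 11. Rearrange 9 with catalytic ZnI2 (Meinwald 1,2-hydride shift) to (2R)-7-(benzyloxy)-6-bromo-2-[3,4,5-tris(benzyloxy)phenyl]chroman-3-one F5. Reduce with L-Selectride/LiBr at −78 °C to the 2,3-cis alcohol (2R,3R)-7-(benzyloxy)-6-bromo-2-[3,4,5-tris(benzyloxy)phenyl]chroman-3-ol F6. Oxidise C4 with DDQ/2-ethoxyethanol to (2R,3R,4S)-7-(benzyloxy)-6-bromo-4-(2-ethoxyethoxy)-2-[3,4,5-tris(benzyloxy)phenyl]chroman-3-ol F7 (ether trans to the 3-OH), and acetylate (Ac2O, DMAP, pyridine) to its 3-acetate (2R,3R,4S)-7-(benzyloxy)-6-bromo-4-(2-ethoxyethoxy)-2-[3,4,5-tris(benzyloxy)phenyl]chroman-3-yl acetate F8. Coupling F8 with 10 under TMSOTf as in step 6 gives 11.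

Step 6 (Friedel–Crafts at C8). C8 is flanked by two oxygens and deactivated by the C6 bromine, 8 can alkylate itself, and the arylthio group could migrate to the top-unit cation. The fallback sets out from 6 and comes back at 14. Hydroborate 6 (BH3·SMe2, then NaOH/H2O2) to the sulfur-free 2,3-trans alcohol (2R,3S)-7-(benzyloxy)-6-bromo-2-[3,4,5-tris(benzyloxy)phenyl]chroman-3-ol F9. Use it in four-fold excess with 8 and TMSOTf to obtain the top–middle dimer with a C4 methylene in the middle unit F10. Oxidise that benzylic position with DDQ/MeOH to the 4-methoxy dimer (methoxy cis to the 3-OH) F11, and couple F11 with 13 under TMSOTf to reach 14.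

**Further compounds**
F1 | step 3 | (E)-1-[4-(benzyloxy)-5-bromo-2-hydroxyphenyl]-3-(dimethylamino)prop-2-en-1-one | CN(C)/C=C/C(=O)c1cc(Br)c(OCc2ccccc2)cc1O
F2 | step 3 | 7-(benzyloxy)-6-bromo-4H-chromen-4-one | O=c1ccoc2cc(OCc3ccccc3)c(Br)cc12
F3 | step 3 | (2S)-7-(benzyloxy)-6-bromo-2-[3,4,5-tris(benzyloxy)phenyl]chroman-4-one | O=C1C[C@@H](c2cc(OCc3ccccc3)c(OCc3ccccc3)c(OCc3ccccc3)c2)Oc2cc(OCc3ccccc3)c(Br)cc12
F4 | step 3 | (2S,4S)-7-(benzyloxy)-6-bromo-2-[3,4,5-tris(benzyloxy)phenyl]chroman-4-ol | O[C@H]1C[C@@H](c2cc(OCc3ccccc3)c(OCc3ccccc3)c(OCc3ccccc3)c2)Oc2cc(OCc3ccccc3)c(Br)cc12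
F5 | step 4 | (2R)-7-(benzyloxy)-6-bromo-2-[3,4,5-tris(benzyloxy)phenyl]chroman-3-one | c1ccccc1COc1cc2O[C@H](c3cc(OCc4ccccc4)c(OCc4ccccc4)c(OCc4ccccc4)c3)C(=O)Cc2cc1Br
F6 | step 4 | (2R,3R)-7-(benzyloxy)-6-bromo-2-[3,4,5-tris(benzyloxy)phenyl]chroman-3-ol | c1ccccc1COc1cc2O[C@H](c3cc(OCc4ccccc4)c(OCc4ccccc4)c(OCc4ccccc4)c3)[C@H](O)Cc2cc1Br
F7 | step 4 | (2R,3R,4S)-7-(benzyloxy)-6-bromo-4-(2-ethoxyethoxy)-2-[3,4,5-tris(benzyloxy)phenyl]chroman-3-ol | c1ccccc1COc1cc2O[C@H](c3cc(OCc4ccccc4)c(OCc4ccccc4)c(OCc4ccccc4)c3)[C@H](O)[C@@H](OCCOCC)c2cc1Br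
F8 | step 4 | (2R,3R,4S)-7-(benzyloxy)-6-bromo-4-(2-ethoxyethoxy)-2-[3,4,5-tris(benzyloxy)phenyl]chroman-3-yl acetate | c1ccccc1COc1cc2O[C@H](c3cc(OCc4ccccc4)c(OCc4ccccc4)c(OCc4ccccc4)c3)[C@H](OC(C)=O)[C@@H](OCCOCC)c2cc1Br
F9 | step 6 | (2R,3S)-7-(benzyloxy)-6-bromo-2-[3,4,5-tris(benzyloxy)phenyl]chroman-3-ol | c1ccccc1COc1cc2O[C@H](c3cc(OCc4ccccc4)c(OCc4ccccc4)c(OCc4ccccc4)c3)[C@@H](O)Cc2cc1Br
F10 | step 6 | top–middle dimer with C4 methylene in the middle unit (top unit as in 11; middle unit 2,3-trans 3-OH) | c1ccccc1COc1cc2O[C@H](c3cc(OCc4ccccc4)c(OCc4ccccc4)c(OCc4ccccc4)c3)[C@H](OC(C)=O)[C@H](c2cc1Br)c1c(OCc3ccccc3)c(Br)cc2C[C@H](O)[C@@H](c3cc(OCc4ccccc4)c(OCc4ccccc4)c(OCc4ccccc4)c3)Oc12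
F11 | step 6 | 4-methoxy dimer (F10 with OMe at C4 of the middle unit, cis to its 3-OH) | c1ccccc1COc1cc2O[C@H](c3cc(OCc4ccccc4)c(OCc4ccccc4)c(OCc4ccccc4)c3)[C@H](OC(C)=O)[C@H](c2cc1Br)c1c(OCc3ccccc3)c(Br)cc2[C@H](OC)[C@H](O)[C@@H](c3cc(OCc4ccccc4)c(OCc4ccccc4)c(OCc4ccccc4)c3)Oc12
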